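**Plan**
- The C1–OH bond is traced back to a C1–B bond; C1–B and C6–C1' are then cut together across a C1–C6 aryne of the dimethoxybenzene ring.
- Enabling feature: ring carbons C1 (hydroxyl) and C6 (heneicosyl, C1'–C21') are neighbours, and C1 lies beside the C2 methoxy group, which polarises the aryne so that carbon enters at C6 and the metal ends at C1.
- Forward: 3,5-dimethoxyphenol is turned into an ortho-iodoaryl triflate (carbamate, ortho-iodination, hydrolysis, triflation); heneicosan-1-ol gives the bromide, then the Grignard reagent.
- The chain, the ring and boron are joined in one flask; oxidation of C1–B then gives the phenol.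
- No ring is formed (the benzene ring is bought) and the target has no stereocentre, so no stereocontrol is needed.

Key step: step 7

Remark: an ortho-magnesiated aryl triflate is expected to lose triflate even at low temperature, so the chain Grignard reagent itself performs the iodine–magnesium exchange (one equivalent ends as 1-iodoheneicosane) and no second carbon nucleophile meets the aryne; the dimethyl boronate is moisture-sensitive and is carried on crude after a non-aqueous work-up.

Step 1
Reactants: 1 3,5-dimethoxyphenol; 2 N,N-diethylcarbamoyl chloride
Product: 3 3,5-dimethoxyphenyl N,N-diethylcarbamate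
Conditions: K2CO3, MeCN, reflux
Reagents that add atoms: none
Why: O-carbamoylation of the phenoxide formed with K2CO3 (acyl substitution at the carbamoyl chloride) installs the strongest oxygen-based directing group for the metalation that follows.

Step 2
Reactants: 3 3,5-dimethoxyphenyl N,N-diethylcarbamate
Product: 5 2-iodo-3,5-dimethoxyphenyl N,N-diethylcarbamate, via 2-lithio-3,5-dimethoxyphenyl N,N-diethylcarbamate 4 (not isolated)
Conditions: s-BuLi, TMEDA, THF, −78 °C; then I2 in THF, −78 °C → rt
Reagents that add atoms: iodine, II
Why: Directed ortho metalation, in which the carbamate and the neighbouring methoxy group together direct s-BuLi/TMEDA to the carbon between them rather than to the carbon between the two weaker methoxy directors; the aryllithium 4 is held at −78 °C to prevent the anionic ortho-Fries shift and is then iodinated.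

Step 3
Reactants: 5 2-iodo-3,5-dimethoxyphenyl N,N-diethylcarbamate
Product: 6 2-iodo-3,5-dimethoxyphenol
Conditions: NaOH, EtOH/H2O, reflux, Ar; acidic work-up
Reagents that add atoms: none
Why: Alkaline hydrolysis of the aryl carbamate (acyl substitution with the 2-iodophenoxide as leaving group) needs forcing conditions, which the methyl ethers and the aryl iodide tolerate.

Step 4
Reactants: 6 2-iodo-3,5-dimethoxyphenol
Product: 7 2-iodo-3,5-dimethoxyphenyl trifluoromethanesulfonate
Conditions: Tf2O, pyridine, CH2Cl2, 0 °C
Reagents that add atoms: trifluoromethanesulfonic anhydride, O=S(=O)(OS(=O)(=O)C(F)(F)F)C(F)(F)F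
Why: O-sulfonylation of the phenol with Tf2O and pyridine is fast at 0 °C and places the leaving group ortho to iodine, as the aryne precursor requires.

Step 5
Reactants: 8 heneicosan-1-ol
Product: 9 1-bromoheneicosane
Conditions: CBr4, PPh3, CH2Cl2, 0 °C → rt
Reagents that add atoms: carbon tetrabromide, BrC(Br)(Br)Br
Why: Appel reaction, in which the alcohol is activated as an alkoxyphosphonium salt and displaced by bromide in an SN2 step at the unhindered primary carbon.

Step 6
Reactants: 9 1-bromoheneicosane
Product: 10 heneicosylmagnesium bromide
Conditions: Mg turnings, I2 (cat.), THF, 45 °C, slow addition of 9; titrated solution used directly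
Reagents that add atoms: magnesium, [Mg]
Why: Grignard formation by insertion of magnesium into the primary C–Br bond is routine for long-chain bromides, and slow addition in warm THF limits Wurtz coupling and keeps the reagent in solution.

Step 7
Reactants: 7 2-iodo-3,5-dimethoxyphenyl trifluoromethanesulfonate; 10 heneicosylmagnesium bromide; 11 trimethyl borate
Product: 15 dimethyl (2-heneicosyl-4,6-dimethoxyphenyl)boronate, via 2-(bromomagnesio)-3,5-dimethoxyphenyl trifluoromethanesulfonate 12 (not isolated), via 3,5-dimethoxybenzyne 13 (not isolated), via (2-heneicosyl-4,6-dimethoxyphenyl)magnesium bromide 14 (not isolated)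
Conditions: 10 (2.5 equiv), LiCl (2.5 equiv), THF, −20 °C, 7 added over 1 h, then 0 °C; 11 (4 equiv), −40 °C → rt; solvent removed, dry hexane, filtration under Ar, crude used
Reagents that add atoms: none
Why: Iodine–magnesium exchange at C1 of 7 by 10, favoured because the aryl carbanion is flanked by triflate and methoxy, gives 12, which expels bromomagnesium triflate to give the C1–C6 aryne 13. A second equivalent of 10 adds its C1' carbon to C6 (carbomagnesiation), and the C1 arylmagnesium 14 so formed is captured by B(OMe)3 with loss of methoxide to give 15. The closest known reaction type is the addition of Grignard reagents to arynes released from 2-iodoaryl sulfonates, followed by electrophilic trapping of the new arylmagnesium. No ring closes and no stereocentre is created. The selectivity needed is regiochemical: the inductively withdrawing C2 methoxy group distorts the aryne and stabilises negative charge at C1, so the nucleophile should enter at C6, while the C4 methoxy group, meta to C6, has little influence. Slow addition of 7 to an excess of 10 keeps the aryne concentration low, so that the primary alkyl Grignard reagent and not the hindered arylmagnesium 14 captures it.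

Step 8
Reactants: 15 dimethyl (2-heneicosyl-4,6-dimethoxyphenyl)boronate
Product: 16 6-n-heneicosyl-2,4-dimethoxyphenol
Conditions: 30% aq H2O2, 2 M aq NaOH, THF, 0 °C, Ar; then aq Na2S2O3, aq NH4Cl
Reagents that add atoms: hydrogen peroxide, OO
Why: Boronate oxidation, in which hydroperoxide adds to boron and the aryl group migrates from boron to oxygen so that the hydroxyl appears exactly at C1; low temperature, argon and a reductive quench limit further oxidation of the electron-rich phenol.

**Compound list**
1 | 3,5-dimethoxyphenol | COc1cc(O)cc(OC)c1 | starting material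
2 | N,N-diethylcarbamoyl chloride | CCN(CC)C(Cl)=O | starting material
3 | 3,5-dimethoxyphenyl N,N-diethylcarbamate | CCN(CC)C(=O)Oc1cc(OC)cc(OC)c1 | intermediate
4 | 2-lithio-3,5-dimethoxyphenyl N,N-diethylcarbamate | CCN(CC)C(=O)Oc1cc(OC)cc(OC)c1[Li] | intermediate
5 | 2-iodo-3,5-dimethoxyphenyl N,N-diethylcarbamate | CCN(CC)C(=O)Oc1cc(OC)cc(OC)c1I | intermediate
6 | 2-iodo-3,5-dimethoxyphenol | Oc1cc(OC)cc(OC)c1I | intermediate
7 | 2-iodo-3,5-dimethoxyphenyl trifluoromethanesulfonate | COc1cc(OC)c(I)c(OS(=O)(=O)C(F)(F)F)c1 | intermediate
8 | heneicosan-1-ol | CCCCCCCCCCCCCCCCCCCCCO | starting material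
9 | 1-bromoheneicosane | CCCCCCCCCCCCCCCCCCCCCBr | intermediate
10 | heneicosylmagnesium bromide | CCCCCCCCCCCCCCCCCCCCC[Mg]Br | intermediate
11 | trimethyl borate | COB(OC)OC | starting material
12 | 2-(bromomagnesio)-3,5-dimethoxyphenyl trifluoromethanesulfonate | COc1cc(OC)c([Mg]Br)c(OS(=O)(=O)C(F)(F)F)c1 | intermediate
13 | 3,5-dimethoxybenzyne (1,2-didehydro-3,5-dimethoxybenzene) | COC1=CC(OC)=CC#C1 | intermediate
14 | (2-heneicosyl-4,6-dimethoxyphenyl)magnesium bromide | CCCCCCCCCCCCCCCCCCCCCc1cc(OC)cc(OC)c1[Mg]Br | intermediate
15 | dimethyl (2-heneicosyl-4,6-dimethoxyphenyl)boronate | CCCCCCCCCCCCCCCCCCCCCc1cc(OC)cc(OC)c1B(OC)OC | intermediate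
16 | 6-n-heneicosyl-2,4-dimethoxyphenol | CCCCCCCCCCCCCCCCCCCCCc1cc(OC)cc(OC)c1O | target

**Step count**
Total: 8 steps. Longest linear sequence: 6 steps (steps 1, 2, 3, 4, 7, 8); the chain branch (steps 5 and 6) joins at step 7.

**Steps most likely to fail**

First, step 7. What may go wrong is capture of the aryne by the arylmagnesium already formed (oligoaryl formation), attack of the alkyl Grignard reagent at the triflate sulfur instead of at iodine, or insufficient regiocontrol in the addition. The fallback sets out from 1 and 10 and replaces the aryne by a cross-coupling and halogenation sequence. Phenol 1 is triflated (Tf2O, pyridine) to 3,5-dimethoxyphenyl trifluoromethanesulfonate F1. Kumada coupling of F1 with 10 under iron catalysis (Fe(acac)3, THF/NMP) gives 1-heneicosyl-3,5-dimethoxybenzene F2. Bromination with NBS in CH2Cl2 should occur ortho to the chain and para to one methoxy group, as with other 5-alkylresorcinol dimethyl ethers, to give 2-bromo-1-heneicosyl-3,5-dimethoxybenzene F3. Bromine–lithium exchange with n-BuLi in THF at −78 °C gives (2-heneicosyl-4,6-dimethoxyphenyl)lithium F4, which is quenched with 11 to rejoin the route at 15.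

Second, step 2. What may go wrong is migration of the carbamoyl group from oxygen to the lithiated carbon (anionic ortho-Fries shift) or addition of s-BuLi to the carbamate carbonyl before the iodine arrives. The fallback sets out from 1 and uses an acetal directing group that can neither migrate nor be attacked. Phenol 1 is converted with MOMCl and iPr2NEt into 1-(methoxymethoxy)-3,5-dimethoxybenzene F5. Ortho-lithiation with n-BuLi/TMEDA in THF at 0 °C gives 2-lithio-1-(methoxymethoxy)-3,5-dimethoxybenzene F6, and iodine gives 2-iodo-1-(methoxymethoxy)-3,5-dimethoxybenzene F7. HCl in methanol removes the acetal and rejoins the route at 6, which also avoids the forcing hydrolysis of step 3.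

Third, step 8. What may go wrong is further oxidation of the very electron-rich phenoxide by peroxide or air towards quinone-type products, and base-induced protodeboronation of the hindered boronate. The fallback sets out from 7 and 10, generates 14 as in step 7 and oxygenates it directly, so that no oxidant is present once the phenol is free. At −78 °C, 14 is treated with bis(trimethylsilyl) peroxide (electrophilic oxygenation of a Grignard reagent) to give (2-heneicosyl-4,6-dimethoxyphenoxy)trimethylsilane F8. Dilute HCl in THF removes the silyl group and rejoins the route at 16.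

**Further compounds**
F1 | step 7 | 3,5-dimethoxyphenyl trifluoromethanesulfonate | COc1cc(OC)cc(OS(=O)(=O)C(F)(F)F)c1
F2 | step 7 | 1-heneicosyl-3,5-dimethoxybenzene | CCCCCCCCCCCCCCCCCCCCCc1cc(OC)cc(OC)c1
F3 | step 7 | 2-bromo-1-heneicosyl-3,5-dimethoxybenzene | CCCCCCCCCCCCCCCCCCCCCc1cc(OC)cc(OC)c1Br
F4 | step 7 | (2-heneicosyl-4,6-dimethoxyphenyl)lithium | CCCCCCCCCCCCCCCCCCCCCc1cc(OC)cc(OC)c1[Li]
F5 | step 2 | 1-(methoxymethoxy)-3,5-dimethoxybenzene | COCOc1cc(OC)cc(OC)c1
F6 | step 2 | 2-lithio-1-(methoxymethoxy)-3,5-dimethoxybenzene | COCOc1cc(OC)cc(OC)c1[Li]
F7 | step 2 | 2-iodo-1-(methoxymethoxy)-3,5-dimethoxybenzene | COCOc1cc(OC)cc(OC)c1I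
F8 | step 8 | (2-heneicosyl-4,6-dimethoxyphenoxy)trimethylsilane | CCCCCCCCCCCCCCCCCCCCCc1cc(OC)cc(OC)c1O[Si](C)(C)C
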